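The cyclohexenone ring (C1 carbonyl, C2=C3 alkene, nonadecyl chain on C3) is cut at C2–C3 and at C4–C5. This leaves a two-carbon piece, C3–C4 with the chain, and a four-carbon piece, C5–C6–C1–C2 with the oxygen: henicos-1-yne and 2-(trimethylsiloxy)buta-1,3-diene. A cobalt-catalysed [4+2] cycloaddition joins them in one operation, making both bonds and the six-membered ring; a pyridine-imine ligand places the chain 1,3 to oxygen. The step exploits the 1,3-relation between the C1 oxygen and the C3 branch: the target is the conjugated keto tautomer of a 1-siloxycyclohexa-1,4-diene with C1=C6 and C3=C4 alkenes. Aqueous acid then unveils the enone.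

Key step: step 2

Remark on the chemistry: the target has no stereocentre and its only alkene is endocyclic, so no stereodescriptor is needed. 1-Bromononadecane is assumed to be a purchasable starting material.

Step 1
Reactants: 1 1-bromononadecane
Product: 2 henicos-1-yne
Conditions: LiC≡CH·H2NCH2CH2NH2 (1.5 equiv), DMSO/THF, 0 °C to rt
Reagents that add atoms: lithium acetylide–ethylenediamine complex, [Li+].[C-]#C.NCCN
Why: SN2 alkylation of an acetylide anion by an unhindered primary bromide in a dipolar aprotic medium should give the terminal alkyne, the THF co-solvent keeping the long-chain bromide in solution.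

Step 2
Reactants: 2 henicos-1-yne; 3 2-(trimethylsiloxy)buta-1,3-diene (1.5 equiv)
Product: 4 trimethyl[(5-nonadecylcyclohexa-1,4-dien-1-yl)oxy]silane
Conditions: CoBr2(N-mesityl-1-(pyridin-2-yl)methanimine) (10 mol%), Zn powder (20 mol%), ZnI2 (20 mol%), Fe powder (10 mol%), CH2Cl2, rt; then filtration through a short silica pad (pentane)
Reagents that add atoms: none
Why: Zinc should reduce the divalent cobalt bromide complex to a monovalent cobalt species which, made cationic by ZnI2, binds the s-cis diene 3 and the alkyne 2, couples them oxidatively to a cobaltacycle (first C–C bond) and closes the ring by allyl shift and reductive elimination (second C–C bond), a formal [4+2] cycloaddition. The closest known reaction type is the cobalt-catalysed neutral Diels–Alder reaction of unactivated terminal alkynes with 2-substituted buta-1,3-dienes, 2-siloxy dienes included, which gives cyclohexa-1,4-dienes. The single six-membered carbocycle is closed by intermolecular [4+2] annulation of the four-carbon diene and the two-carbon alkyne unit, the last bond arising by C–C reductive elimination at cobalt. No stereocentre is formed. The step needs 1,3-regioselectivity (chain-bearing alkyne carbon bonded to the CH2 next to the siloxy carbon) over the 1,4-mode, and chemoselectivity over alkyne cyclotrimerisation; the pyridine-imine ligand directs the 1,3-mode (a chelating bisphosphine would direct 1,4), which it can do because the alkyne has one substituted and one unsubstituted terminus and the diene a single 2-substituent, while the excess of diene should keep trimerisation down. The addition is atom-economic and leaves no co-product.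

Step 3
Reactants: 4 trimethyl[(5-nonadecylcyclohexa-1,4-dien-1-yl)oxy]silane
Product: 6 3-nonadecylcyclohex-2-en-1-one, via 3-nonadecylcyclohex-3-en-1-one 5 (not isolated)
Conditions: 2 M aq HCl, THF (degassed, argon), rt then 50 °C
Reagents that add atoms: none
Why: Acid hydrolysis of the silyl enol ether (C-protonation at ring C6, loss of trimethylsilanol) should give the deconjugated ketone 5, and acid-catalysed prototropic isomerisation through the dienol then moves the C3=C4 alkene to C2=C3, the conjugated trisubstituted enone being the thermodynamic isomer.

Compound list
1 | 1-bromononadecane | CCCCCCCCCCCCCCCCCCCBr | starting material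
2 | henicos-1-yne | CCCCCCCCCCCCCCCCCCCC#C | intermediate
3 | 2-(trimethylsiloxy)buta-1,3-diene, i.e. (buta-1,3-dien-2-yloxy)trimethylsilane | C=CC(=C)O[Si](C)(C)C | starting material
4 | trimethyl[(5-nonadecylcyclohexa-1,4-dien-1-yl)oxy]silane | CCCCCCCCCCCCCCCCCCCC1=CCC=C(O[Si](C)(C)C)C1 | intermediate
5 | 3-nonadecylcyclohex-3-en-1-one | CCCCCCCCCCCCCCCCCCCC1=CCCC(=O)C1 | intermediate
6 | 3-nonadecylcyclohex-2-en-1-one | CCCCCCCCCCCCCCCCCCCC1=CC(=O)CCC1 | target

Total step count: 3
Longest linear sequence: 3 steps (1 → 2 → 4 → 6)

Steps most likely to fail

Step 2. The risk is erosion of regiocontrol, with the 1,4-mode of ring closure competing with the 1,3-mode, and cobalt-mediated cyclotrimerisation of the alkyne. The fallback keeps the same two ring bonds (C2–C3 and C4–C5) but makes them by a thermal, polarity-controlled Diels–Alder reaction. It sets out from 2 and comes back to the route at 6.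
- Deprotonation of 2 (n-BuLi, THF, −78 °C) and quench with methyl chloroformate should give methyl docos-2-ynoate F1.
- Heating F1 with diene 3 (toluene, 150 °C, sealed tube) should give methyl 2-nonadecyl-4-[(trimethylsilyl)oxy]cyclohexa-1,4-diene-1-carboxylate F2. The nucleophilic CH2 terminus next to the siloxy carbon bonds to the chain-bearing β-carbon of the ynoate, so the chain again ends up 1,3 to oxygen.
- Dilute HCl in THF should unveil methyl 2-nonadecyl-4-oxocyclohex-1-ene-1-carboxylate F3.
- Saponification (KOH, aq MeOH, reflux) and acidification with warming should pass through 2-nonadecyl-4-oxocyclohex-2-ene-1-carboxylic acid F4, a vinylogous β-keto acid that loses carbon dioxide to give 6.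

Step 3. The risk is aerobic dehydrogenation of the dihydroaromatic ring (aromatisation) in warm acid, and stalling of the double-bond migration at the deconjugated stage. The fallback replaces the one-pot acid process by a two-stage anionic sequence. It sets out from 4 and comes back at 6, and it makes no compound outside the list (entry F0).
- Buffered fluoride cleavage of the Si–O bond (TBAF, AcOH, THF, 0 °C, argon) should allow 5 to be isolated.
- A separate amine-base isomerisation (DBU, CH2Cl2, rt), running through the dienolate, should then move the alkene into conjugation to give 6.

Step 1. The risk is slow substitution because the C19 bromide dissolves poorly in DMSO, with E2 elimination of HBr taking over. The fallback reverses the polarity of the chain and builds the alkyne by one-carbon homologation of an aldehyde. It sets out from 1 and comes back at 2.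
- Magnesium in THF should convert 1 into nonadecylmagnesium bromide F5.
- Formylation with DMF and acidic work-up (Bouveault aldehyde synthesis) should give icosanal F6.
- Ohira–Bestmann alkynylation (dimethyl (1-diazo-2-oxopropyl)phosphonate, K2CO3, MeOH/THF, rt) should give 2.

Further compounds
F1 | step 2 | methyl docos-2-ynoate | CCCCCCCCCCCCCCCCCCCC#CC(=O)OC
F2 | step 2 | methyl 2-nonadecyl-4-[(trimethylsilyl)oxy]cyclohexa-1,4-diene-1-carboxylate | CCCCCCCCCCCCCCCCCCCC1=C(C(=O)OC)CC=C(O[Si](C)(C)C)C1
F3 | step 2 | methyl 2-nonadecyl-4-oxocyclohex-1-ene-1-carboxylate | CCCCCCCCCCCCCCCCCCCC1=C(C(=O)OC)CCC(=O)C1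
F4 | step 2 | 2-nonadecyl-4-oxocyclohex-2-ene-1-carboxylic acid | CCCCCCCCCCCCCCCCCCCC1=CC(=O)CCC1C(=O)O
F0 | step 3 | none | none
F5 | step 1 | nonadecylmagnesium bromide | CCCCCCCCCCCCCCCCCCC[Mg]Br
F6 | step 1 | icosanal | CCCCCCCCCCCCCCCCCCCC=O
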